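The route rests on opening ring C of the flavanone at the aryl ether bond O1–C8a. O1 ties the benzylic stereocentre C2 to C8a of ring A, and C8a lies ortho to C4a, which carries the C4–C3–C2 chain, so a resorcinol-derived acetophenone supplies C8a as a phenol carbon that is activated as its triflate. A single palladium-catalysed intramolecular aryl etherification then joins the C2 hydroxyl to C8a and closes ring C while the C2–O bond, and with it the S configuration, stays intact. Its precursor is an anti-(1S,3S)-1,3-diol bearing the ortho triflate, both prenyl groups and a MOM ether; C4 is oxidised afterwards.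

Key step: step 7

Remark on numbering: ring atoms carry flavanone numbers throughout (O1, C2, C3, C4, C4a, C5 to C8, C8a; ring A is the benzo ring, ring C the pyranone).

Remark on configuration: with the anisyl carbinol fixed as S, the 1,3-diol whose two carbinol centres are both S is the anti isomer, and the syn isomer is (1R,3S). The anti-(1S,3S) diol is used because one reagent-controlled double reduction sets both centres. It closes to the 2,4-cis-(2S,4S)-flavan-4-ol, and the C4 centre is erased in step 8.

Remark on twofold steps: in steps 1, 3 and 6 the singly reacted species is numbered as a non-isolated intermediate and drawn as the isomer assumed to form first. The outcome does not depend on the order of the two events.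

Step 1
Reactants: 1 2,4-dihydroxyacetophenone
Product: 3 1-(2,4-dihydroxy-3,5-diiodophenyl)ethan-1-one, via 1-(2,4-dihydroxy-3-iodophenyl)ethan-1-one 2 (not isolated)
Conditions: NIS (2.1 equiv), MeCN, 0 °C to rt
Reagents that add atoms: N-iodosuccinimide, O=C1CCC(=O)N1I
Why: Electrophilic aromatic iodination, in which C3 and C5 are the only ring positions ortho or para to both hydroxyl groups, so the resorcinol core should take up exactly two iodine atoms there while the deactivated C6 position and the acetyl methyl are left alone.

Step 2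
Reactants: 3 1-(2,4-dihydroxy-3,5-diiodophenyl)ethan-1-one
Product: 4 1-[2-hydroxy-3,5-diiodo-4-(methoxymethoxy)phenyl]ethan-1-one
Conditions: MOMCl (1.1 equiv), K2CO3, acetone, 0 °C to rt
Reagents that add atoms: chloromethyl methyl ether, COCCl
Why: Williamson-type O-alkylation (MOM ether formation), selective because the 2-hydroxyl is locked in a hydrogen bond to the acetyl carbonyl, so the more acidic 4-phenoxide should be the one alkylated when close to one equivalent of MOMCl is used.

Step 3
Reactants: 4 1-[2-hydroxy-3,5-diiodo-4-(methoxymethoxy)phenyl]ethan-1-one; 5 tributyl(3-methylbut-2-en-1-yl)stannane (2.6 equiv)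
Product: 7 1-[2-hydroxy-4-(methoxymethoxy)-3,5-bis(3-methylbut-2-en-1-yl)phenyl]ethan-1-one, via 1-[2-hydroxy-3-iodo-4-(methoxymethoxy)-5-(3-methylbut-2-en-1-yl)phenyl]ethan-1-one 6 (not isolated)
Conditions: Pd(PPh3)4 (10 mol%), DMF, 95 °C
Reagents that add atoms: none
Why: Twofold Stille coupling, in which zerovalent palladium inserts readily into both aryl C–I bonds and the allylpalladium intermediate reductively eliminates at its unsubstituted terminus, so both iodides should be replaced by linear 3-methylbut-2-enyl groups without disturbing the MOM ether or the chelated phenol.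

Step 4
Reactants: 7 1-[2-hydroxy-4-(methoxymethoxy)-3,5-bis(3-methylbut-2-en-1-yl)phenyl]ethan-1-one
Product: 8 6-acetyl-3-(methoxymethoxy)-2,4-bis(3-methylbut-2-en-1-yl)phenyl trifluoromethanesulfonate
Conditions: Tf2O, pyridine, CH2Cl2, −10 to 0 °C
Reagents that add atoms: trifluoromethanesulfonic anhydride, O=S(=O)(OS(=O)(=O)C(F)(F)F)C(F)(F)F
Why: Phenol O-sulfonylation (triflation), in which the only remaining hydroxyl should be converted into the aryl triflate faster than the methyl ketone can enolise under pyridine buffering at low temperature, with the MOM ether and the prenyl alkenes untouched.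

Step 5
Reactants: 8 6-acetyl-3-(methoxymethoxy)-2,4-bis(3-methylbut-2-en-1-yl)phenyl trifluoromethanesulfonate; 9 4-methoxybenzoyl chloride
Product: 10 3-(methoxymethoxy)-6-[3-(4-methoxyphenyl)-3-oxopropanoyl]-2,4-bis(3-methylbut-2-en-1-yl)phenyl trifluoromethanesulfonate (1,3-diketone, mainly enol)
Conditions: MgBr2·OEt2, i-Pr2NEt, CH2Cl2, rt
Reagents that add atoms: none
Why: Crossed Claisen-type C-acylation by soft enolisation, in which MgBr2 and the amine generate the magnesium enolate of the methyl ketone under conditions too mild to attack the aryl triflate, and the product is held as its magnesium diketonate, which should stop a second acylation.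

Step 6
Reactants: 10 the 1,3-diketone
Product: 12 6-[(1S,3S)-1,3-dihydroxy-3-(4-methoxyphenyl)propyl]-3-(methoxymethoxy)-2,4-bis(3-methylbut-2-en-1-yl)phenyl trifluoromethanesulfonate (anti diol), via (1S)-1-hydroxy-3-oxo mono-reduction product 11 (not isolated)
Conditions: RuCl[(S,S)-TsDPEN](p-cymene) (3 mol%), HCO2H/Et3N (5:2), EtOAc, 40 °C
Reagents that add atoms: none
Why: Noyori–Ikariya asymmetric transfer hydrogenation, in which the (S,S)-TsDPEN ruthenium hydride reduces each aryl ketone under catalyst control from the face that gives the S carbinol (the sense in which acetophenone gives (S)-1-phenylethanol), so C2 and C4 should both be set S (anti diol), the prenyl alkenes and the triflate are inert to the metal hydride, and any mismatched reduction ends in the separable syn diol instead of the enantiomer.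

Step 7
Reactants: 12 the anti-(1S,3S) diol triflate
Product: 13 (2S,4S)-7-(methoxymethoxy)-2-(4-methoxyphenyl)-6,8-bis(3-methylbut-2-en-1-yl)chroman-4-ol (2,4-cis)
Conditions: Pd2(dba)3 (2.5 mol%), t-BuXPhos (7.5 mol%), K3PO4, toluene, 80 °C
Reagents that add atoms: none
Why: Zerovalent palladium carrying the bulky biarylphosphine adds oxidatively into the C8a–OTf bond, the C2 hydroxyl binds to the arylpalladium centre and is deprotonated by phosphate, and C–O reductive elimination from the resulting seven-membered palladacycle forms O1–C8a. The closest known reaction type is the Buchwald–Hartwig-type intramolecular etherification of aryl halides or triflates by tethered secondary alcohols, which is established for chromans, 2-aryl-substituted ones included. Ring C is closed as a six-membered cyclic aryl ether by bond formation at the arene carbon C8a (exo closure onto the arylpalladium carbon), not at C2. No stereocentre is created: the C2–O bond made in step 6 is never broken, so C2 keeps its S configuration, and the 4S carbinol becomes the cis partner, which lets both ring substituents sit equatorial. The step needs site selectivity between the two hydroxyls and chemoselectivity against β-hydride elimination and S–O cleavage of the triflate; ring size secures the first, since the C4 alkoxide could only close a four-membered ring and, bound as a five-membered chelate, should be poorly aligned for β-hydride elimination, while the di-tert-butylbiaryl ligand accelerates reductive elimination and the insoluble weak base keeps free alkoxide, and with it sulfonyl transfer, to a minimum.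

Step 8
Reactants: 13 the (2S,4S)-flavan-4-ol
Product: 14 (2S)-7-(methoxymethoxy)-2-(4-methoxyphenyl)-6,8-bis(3-methylbut-2-en-1-yl)chroman-4-one
Conditions: Dess–Martin periodinane, NaHCO3, CH2Cl2, 0 °C to rt
Reagents that add atoms: none
Why: Dess–Martin oxidation of a secondary benzylic alcohol, in which the buffered, non-basic periodinane should convert the C4 carbinol into the ketone without epimerising C2 (no base to trigger retro-oxa-Michael ring opening) and without touching the prenyl alkenes or the MOM ether.

Step 9
Reactants: 14 the MOM-protected (2S)-flavanone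
Product: 15 (2S)-7-hydroxy-2-(4-methoxyphenyl)-6,8-bis(3-methylbut-2-en-1-yl)chroman-4-one (the target flavanone)
Conditions: 3 M aq HCl, MeOH, 40 °C
Reagents that add atoms: none
Why: Acid-catalysed acetal solvolysis (MOM cleavage), in which dilute HCl in methanol transfers the methoxymethyl group to the solvent at mild temperature, conditions under which the flavanone stereocentre should not racemise and the prenyl groups should not cyclise onto the liberated 7-hydroxyl.

Compound list
1 | 2,4-dihydroxyacetophenone, 1-(2,4-dihydroxyphenyl)ethan-1-one | CC(=O)c1ccc(O)cc1O | starting material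
2 | 1-(2,4-dihydroxy-3-iodophenyl)ethan-1-one | CC(=O)c1ccc(O)c(I)c1O | intermediate (not isolated)
3 | 1-(2,4-dihydroxy-3,5-diiodophenyl)ethan-1-one | CC(=O)c1cc(I)c(O)c(I)c1O | intermediate
4 | 1-[2-hydroxy-3,5-diiodo-4-(methoxymethoxy)phenyl]ethan-1-one | CC(=O)c1cc(I)c(OCOC)c(I)c1O | intermediate
5 | tributyl(3-methylbut-2-en-1-yl)stannane | CCCC[Sn](CCCC)(CCCC)CC=C(C)C | starting material
6 | 1-[2-hydroxy-3-iodo-4-(methoxymethoxy)-5-(3-methylbut-2-en-1-yl)phenyl]ethan-1-one | CC(=O)c1cc(CC=C(C)C)c(OCOC)c(I)c1O | intermediate (not isolated)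
7 | 1-[2-hydroxy-4-(methoxymethoxy)-3,5-bis(3-methylbut-2-en-1-yl)phenyl]ethan-1-one | CC(=O)c1cc(CC=C(C)C)c(OCOC)c(CC=C(C)C)c1O | intermediate
8 | 6-acetyl-3-(methoxymethoxy)-2,4-bis(3-methylbut-2-en-1-yl)phenyl trifluoromethanesulfonate | CC(=O)c1cc(CC=C(C)C)c(OCOC)c(CC=C(C)C)c1OS(=O)(=O)C(F)(F)F | intermediate
9 | 4-methoxybenzoyl chloride | COc1ccc(C(=O)Cl)cc1 | starting material
10 | 3-(methoxymethoxy)-6-[3-(4-methoxyphenyl)-3-oxopropanoyl]-2,4-bis(3-methylbut-2-en-1-yl)phenyl trifluoromethanesulfonate | COc1ccc(C(=O)CC(=O)c2cc(CC=C(C)C)c(OCOC)c(CC=C(C)C)c2OS(=O)(=O)C(F)(F)F)cc1 | intermediate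
11 | 6-[(1S)-1-hydroxy-3-(4-methoxyphenyl)-3-oxopropyl]-3-(methoxymethoxy)-2,4-bis(3-methylbut-2-en-1-yl)phenyl trifluoromethanesulfonate | COc1ccc(C(=O)C[C@H](O)c2cc(CC=C(C)C)c(OCOC)c(CC=C(C)C)c2OS(=O)(=O)C(F)(F)F)cc1 | intermediate (not isolated)
12 | 6-[(1S,3S)-1,3-dihydroxy-3-(4-methoxyphenyl)propyl]-3-(methoxymethoxy)-2,4-bis(3-methylbut-2-en-1-yl)phenyl trifluoromethanesulfonate (anti diol) | COCOc1c(CC=C(C)C)cc([C@@H](O)C[C@H](O)c2ccc(OC)cc2)c(OS(=O)(=O)C(F)(F)F)c1CC=C(C)C | intermediate
13 | (2S,4S)-7-(methoxymethoxy)-2-(4-methoxyphenyl)-6,8-bis(3-methylbut-2-en-1-yl)chroman-4-ol (2,4-cis) | COCOc1c(CC=C(C)C)cc2c(c1CC=C(C)C)O[C@H](c1ccc(OC)cc1)C[C@@H]2O | intermediate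
14 | (2S)-7-(methoxymethoxy)-2-(4-methoxyphenyl)-6,8-bis(3-methylbut-2-en-1-yl)chroman-4-one | COCOc1c(CC=C(C)C)cc2c(c1CC=C(C)C)O[C@H](c1ccc(OC)cc1)CC2=O | intermediate
15 | (2S)-7-hydroxy-2-(4-methoxyphenyl)-6,8-bis(3-methylbut-2-en-1-yl)chroman-4-one (the target flavanone) | COc1ccc([C@@H]2CC(=O)c3cc(CC=C(C)C)c(O)c(CC=C(C)C)c3O2)cc1 | target

Total step count: 9. Longest linear sequence: 9 steps (1 to 15).

Steps most likely to fail

1. Step 7. What may go wrong:
- slow oxidative addition into the doubly ortho-substituted C8a–O triflate bond;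
- base-induced S–O cleavage of the triflate, including transfer of the sulfonyl group to the neighbouring C4 hydroxyl;
- β-hydride elimination from the C2 palladium alkoxide, which reduces the arene and oxidises the carbinol.

Fallback, setting out from 7 and returning at 14: condensation of 7 with N,N-dimethylformamide dimethyl acetal (toluene, 90 °C) should give the enaminone (E)-3-(dimethylamino)-1-[2-hydroxy-4-(methoxymethoxy)-3,5-bis(3-methylbut-2-en-1-yl)phenyl]prop-2-en-1-one F1. Mild acid (PPTS, warm toluene) should close it, with loss of dimethylamine, to 7-(methoxymethoxy)-6,8-bis(3-methylbut-2-en-1-yl)-4H-chromen-4-one F2. Rhodium-catalysed asymmetric 1,4-addition of 4-methoxyphenylboronic acid (Hayashi–Miyaura type, [Rh(OH)(cod)]2 with an electron-poor MeO-BIPHEP-type bisphosphine of the antipode that gives 2S, aqueous toluene) should then deliver 14 directly. This builds the C2–aryl bond and the stereocentre in one known operation and needs no triflate.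

2. Step 6. What may go wrong:
- stalling at the mono-reduced stage, because the diketone is strongly enolised and the anisoyl carbonyl is electron-rich;
- incomplete catalyst control in the second reduction, which erodes the anti selectivity.

Fallback, setting out from 8 and returning at 14: enolisation of 8 with Ipc2BCl and Et3N (antipode chosen for the S carbinol) and addition to 4-methoxybenzaldehyde at −78 °C (chiral boron aldol) should give 6-[(3S)-3-hydroxy-3-(4-methoxyphenyl)propanoyl]-3-(methoxymethoxy)-2,4-bis(3-methylbut-2-en-1-yl)phenyl trifluoromethanesulfonate F3. Narasaka–Prasad reduction (Et2BOMe, NaBH4, THF/MeOH, −78 °C) should give the syn diol 6-[(1R,3S)-1,3-dihydroxy-3-(4-methoxyphenyl)propyl]-3-(methoxymethoxy)-2,4-bis(3-methylbut-2-en-1-yl)phenyl trifluoromethanesulfonate F4, whose enantiomeric purity can be raised by crystallisation. Under the conditions of step 7, F4 should close to (2S,4R)-7-(methoxymethoxy)-2-(4-methoxyphenyl)-6,8-bis(3-methylbut-2-en-1-yl)chroman-4-ol F5 (2,4-trans), which the conditions of step 8 should oxidise to 14.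

3. Step 3. What may go wrong:
- incomplete coupling at the C3 iodide, which is flanked by two oxygen substituents;
- transfer of the allyl group through its substituted terminus, giving reverse-prenyl isomers;
- protodeiodination.

Fallback, setting out from 1 and returning at 7: Pd(PPh3)4-catalysed O-alkylation of the 4-hydroxyl of 1 with tert-butyl 2-methylbut-3-en-2-yl carbonate should give 1-{2-hydroxy-4-[(2-methylbut-3-en-2-yl)oxy]phenyl}ethan-1-one F6. Aromatic Claisen rearrangement (xylene, about 130 °C) should give 1-[2,4-dihydroxy-3-(3-methylbut-2-en-1-yl)phenyl]ethan-1-one F7; any 5-prenyl isomer converges in the next round. The same etherification should give 1-{2-hydroxy-3-(3-methylbut-2-en-1-yl)-4-[(2-methylbut-3-en-2-yl)oxy]phenyl}ethan-1-one F8. A second Claisen rearrangement into the only free ortho position should give 1-[2,4-dihydroxy-3,5-bis(3-methylbut-2-en-1-yl)phenyl]ethan-1-one F9, and MOM protection under the conditions of step 2 should give 7.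

Further compounds
F1 | step 7 | (E)-3-(dimethylamino)-1-[2-hydroxy-4-(methoxymethoxy)-3,5-bis(3-methylbut-2-en-1-yl)phenyl]prop-2-en-1-one | CN(C)/C=C/C(=O)c1cc(CC=C(C)C)c(OCOC)c(CC=C(C)C)c1O
F2 | step 7 | 7-(methoxymethoxy)-6,8-bis(3-methylbut-2-en-1-yl)-4H-chromen-4-one | O=c1ccoc2c(CC=C(C)C)c(OCOC)c(CC=C(C)C)cc12
F3 | step 6 | 6-[(3S)-3-hydroxy-3-(4-methoxyphenyl)propanoyl]-3-(methoxymethoxy)-2,4-bis(3-methylbut-2-en-1-yl)phenyl trifluoromethanesulfonate | COc1ccc([C@@H](O)CC(=O)c2cc(CC=C(C)C)c(OCOC)c(CC=C(C)C)c2OS(=O)(=O)C(F)(F)F)cc1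
F4 | step 6 | 6-[(1R,3S)-1,3-dihydroxy-3-(4-methoxyphenyl)propyl]-3-(methoxymethoxy)-2,4-bis(3-methylbut-2-en-1-yl)phenyl trifluoromethanesulfonate (syn diol) | COCOc1c(CC=C(C)C)cc([C@H](O)C[C@H](O)c2ccc(OC)cc2)c(OS(=O)(=O)C(F)(F)F)c1CC=C(C)C
F5 | step 6 | (2S,4R)-7-(methoxymethoxy)-2-(4-methoxyphenyl)-6,8-bis(3-methylbut-2-en-1-yl)chroman-4-ol (2,4-trans) | COCOc1c(CC=C(C)C)cc2c(c1CC=C(C)C)O[C@H](c1ccc(OC)cc1)C[C@H]2O
F6 | step 3 | 1-{2-hydroxy-4-[(2-methylbut-3-en-2-yl)oxy]phenyl}ethan-1-one | CC(=O)c1ccc(OC(C)(C)C=C)cc1O
F7 | step 3 | 1-[2,4-dihydroxy-3-(3-methylbut-2-en-1-yl)phenyl]ethan-1-one | CC(=O)c1ccc(O)c(CC=C(C)C)c1O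
F8 | step 3 | 1-{2-hydroxy-3-(3-methylbut-2-en-1-yl)-4-[(2-methylbut-3-en-2-yl)oxy]phenyl}ethan-1-one | CC(=O)c1ccc(OC(C)(C)C=C)c(CC=C(C)C)c1O
F9 | step 3 | 1-[2,4-dihydroxy-3,5-bis(3-methylbut-2-en-1-yl)phenyl]ethan-1-one | CC(=O)c1cc(CC=C(C)C)c(O)c(CC=C(C)C)c1O
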